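**Strategy**

Ring B, the enolised cyclohexane-1,3,5-trione, is disconnected at the two bonds that join the carbonyl carbons flanking its quaternary carbon (C3 and C5) to C2 and C6. The quaternary carbon C4 with its methyl and geranyl groups is then the centre of a malonyl unit, and C6, C1, C2 and the C2 acetyl group are acetylacetone. In one operation the acetylacetone dianion is acylated at a methyl carbon by an acid chloride and its central carbon then closes onto the neighbouring methyl ester, which makes both bonds and the ring. The precursor is the (S)-configured acid chloride–methyl ester of methyl(geranyl)malonic acid; its two unlike carboxyl groups decide which flank of C4 carries the acetyl group.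

Key step: step 4

Remark on the structures: no error was found; the acid chloride drawn is (S), it derives from the (R)-half-ester and maps onto the (4R) ring B of the target (descriptors refer to the enol tautomers as drawn).

Assumption: pig liver esterase is taken to hydrolyse the pro-S ester group of 3, the sense expected for a long lipophilic chain beside methyl; this has to be confirmed on the geranyl substrate.

**Route**

Step 1
Reactants: 1 dimethyl methylmalonate; 2 geranyl bromide
Product: 3 dimethyl 2-[(2E)-3,7-dimethylocta-2,6-dien-1-yl]-2-methylpropanedioate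
Conditions: NaH (1.05 equiv), THF, 0 °C; then 2, 0 °C → rt
Reagents that add atoms: none
Why: Malonate alkylation, in which the soft sodium enolate of 1 should displace the primary allylic bromide by SN2 at C1 of the geranyl unit, keeping the 2E double bond and creating the prochiral quaternary carbon.

Step 2
Reactants: 3 dimethyl 2-geranyl-2-methylmalonate
Product: 4 (2R,4E)-2-(methoxycarbonyl)-2,5,9-trimethyldeca-4,8-dienoic acid
Conditions: pig liver esterase, 0.1 M phosphate buffer pH 7.5 with 10% DMSO, rt, pH-stat (1 M NaOH); then 1 M HCl to pH 2–3 at 0 °C, EtOAc
Reagents that add atoms: water, O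
Why: Enzymatic desymmetrisation of a 2,2-disubstituted malonate by enantiotopic-group-selective ester hydrolysis, in which the esterase should cleave only the pro-S ester group and so set the quaternary stereocentre as R, while the carboxylate formed resists a second hydrolysis.

Step 3
Reactants: 4 (R)-half-ester
Product: 5 methyl (2S,4E)-2-(chlorocarbonyl)-2,5,9-trimethyldeca-4,8-dienoate
Conditions: 1-chloro-N,N,2-trimethylprop-1-en-1-amine (1.2 equiv), CH2Cl2, 0 °C → rt; concentrate, use crude
Reagents that add atoms: 1-chloro-N,N,2-trimethylprop-1-en-1-amine, CC(C)=C(Cl)N(C)C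
Why: Acid chloride formation with the Ghosez chloroenamine releases no HCl and should therefore spare the two trisubstituted alkenes, and the quaternary centre cannot epimerise (the descriptor changes from R to S only because COCl outranks CO2Me).

Step 4
Reactants: 5 (S)-acid chloride methyl ester; 6 pentane-2,4-dione
Product: 9 (4R)-2-acetyl-4-[(2E)-3,7-dimethylocta-2,6-dien-1-yl]-3,5-dihydroxy-4-methylcyclohexa-2,5-dien-1-one, via dilithiated pentane-2,4-dione 7 (not isolated), via open-chain triketo ester 8 (not isolated)
Conditions: 6 (3.0 equiv), LDA (6.0 equiv), THF, 0 °C; then 5 in THF, −78 °C → rt → 50 °C; 1 M HCl, 0 °C; NaHCO3 extraction and re-acidification to separate 9 from 6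
Reagents that add atoms: none
Why: Dianion 7 attacks the acid chloride of 5 through its terminal carbon, the more basic and less hindered site, at −78 °C, where the neopentyl-type methyl ester is inert; two further equivalents of 7 then deprotonate triketo ester 8 at C4 and C6 of its octanoate chain. The C6 carbanion, which lies between the two ketones that came from acetylacetone, adds to the ester carbonyl and expels methoxide, a 6-exo-trig Claisen (Dieckmann-type) closure that forms ring B. The closest known reactions are the terminal C-acylation of β-diketone dianions and the base-induced Claisen cyclisation of 3,5,7-triketo esters to acylphloroglucinols. No stereocentre is created: the quaternary carbon has no α-hydrogen, so its configuration is carried over, and the order acid chloride first, ester second places the acetyl-bearing carbon next to the former ester carbon, which gives (4R)-9. The step needs chemoselectivity between the two acyl groups and C- over O-cyclisation; the first rests on the large reactivity gap between COCl and a hindered CO2Me, the second on the reversibility of enol-lactone formation and on the stability of the doubly deprotonated triketone that ends the sequence. An aldol closure to a resorcinol is disfavoured because every ketone of 8 is tied up in an enolate while the ester is not.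

Step 5
Reactants: 10 phloroglucinol; 11 hexanoyl chloride
Product: 12 1-(2,4,6-trihydroxyphenyl)hexan-1-one
Conditions: AlCl3 (4 equiv), PhNO2/CH2Cl2, rt → 50 °C; then ice/aq. HCl
Reagents that add atoms: none
Why: Friedel–Crafts C-acylation of phloroglucinol should stop after one acyl group because the ketone deactivates the ring, and the three equivalent ring positions leave no regiochemical choice.

Step 6
Reactants: 12 hexanoylphloroglucinol; 13 3-methylbut-2-enal
Product: 15 1-(5,7-dihydroxy-2,2-dimethyl-2H-chromen-8-yl)hexan-1-one, via ortho-quinone methide dienone 14 (not isolated)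
Conditions: ethylenediammonium diacetate (10 mol %), toluene, 110 °C; chromatography
Reagents that add atoms: none
Why: Amine-catalysed Knoevenagel-type condensation at a ring carbon of 12 followed by oxa-6π electrocyclisation of dienone 14 builds the 2,2-dimethylchromene; closure through the oxygen ortho to the acyl group gives 15, while closure through the para oxygen gives the 6-acyl isomer, which should form as well and is removed by chromatography.

Step 7
Reactants: 15 hexanoyl chromene; 16 N,N-dimethylmethyleneiminium iodide (Eschenmoser's salt)
Product: 17 1-{6-[(dimethylamino)methyl]-5,7-dihydroxy-2,2-dimethyl-2H-chromen-8-yl}hexan-1-one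
Conditions: Et3N (1.1 equiv), CH2Cl2, 0 °C → rt
Reagents that add atoms: none
Why: Phenol Mannich reaction with a preformed iminium salt should aminomethylate C6, the only free aromatic carbon, and the absence of free formaldehyde avoids the symmetrical bis(chromenyl)methane.

Step 8
Reactants: 17 chromene Mannich base (1.2 equiv); 9 ring B monomer
Product: 19 (4R)-2-acetyl-6-[(8-hexanoyl-5,7-dihydroxy-2,2-dimethyl-2H-chromen-6-yl)methyl]-4-[(2E)-3,7-dimethylocta-2,6-dien-1-yl]-3,5-dihydroxy-4-methylcyclohexa-2,5-dien-1-one, via chromene ortho-quinone methide 18 (not isolated)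
Conditions: 1,4-dioxane, 90 °C, N2 stream
Reagents that add atoms: none
Why: Thermal loss of dimethylamine from the phenolic Mannich base gives ortho-quinone methide 18, which is captured in a Michael addition by C6 of 9, the only unsubstituted nucleophilic carbon of the acidic triketone, so the methylene bridge forms without touching the quaternary stereocentre.

**Compound list**

1 | dimethyl methylmalonate (dimethyl 2-methylpropanedioate) | COC(=O)C(C)C(=O)OC | starting material
2 | geranyl bromide, (2E)-1-bromo-3,7-dimethylocta-2,6-diene | BrC/C=C(\C)CCC=C(C)C | starting material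
3 | dimethyl 2-[(2E)-3,7-dimethylocta-2,6-dien-1-yl]-2-methylpropanedioate | COC(=O)C(C)(C/C=C(\C)CCC=C(C)C)C(=O)OC | intermediate
4 | (2R,4E)-2-(methoxycarbonyl)-2,5,9-trimethyldeca-4,8-dienoic acid | OC(=O)[C@@](C)(C/C=C(\C)CCC=C(C)C)C(=O)OC | intermediate
5 | methyl (2S,4E)-2-(chlorocarbonyl)-2,5,9-trimethyldeca-4,8-dienoate | ClC(=O)[C@@](C)(C/C=C(\C)CCC=C(C)C)C(=O)OC | intermediate
6 | pentane-2,4-dione | CC(=O)CC(C)=O | starting material
7 | dilithium salt of the 1,3-dianion of pentane-2,4-dione (not isolated) | [Li+].[Li+].[CH2-]C(=O)[CH-]C(C)=O | intermediate
8 | methyl (2R,4E)-2-(3,5-dioxohexanoyl)-2,5,9-trimethyldeca-4,8-dienoate, the open-chain triketo ester (not isolated) | CC(=O)CC(=O)CC(=O)[C@@](C)(C/C=C(\C)CCC=C(C)C)C(=O)OC | intermediate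
9 | (4R)-2-acetyl-4-[(2E)-3,7-dimethylocta-2,6-dien-1-yl]-3,5-dihydroxy-4-methylcyclohexa-2,5-dien-1-one (ring B monomer) | O=C1C=C(O)[C@@](C)(C/C=C(\C)CCC=C(C)C)C(O)=C1C(C)=O | intermediate
10 | phloroglucinol (benzene-1,3,5-triol) | Oc1cc(O)cc(O)c1 | starting material
11 | hexanoyl chloride | CCCCCC(Cl)=O | starting material
12 | 1-(2,4,6-trihydroxyphenyl)hexan-1-one | CCCCCC(=O)c1c(O)cc(O)cc1O | intermediate
13 | 3-methylbut-2-enal | CC(C)=CC=O | starting material
14 | 2-hexanoyl-3,5-dihydroxy-6-(3-methylbut-2-en-1-ylidene)cyclohexa-2,4-dien-1-one, the ortho-quinone methide dienone (not isolated) | CCCCCC(=O)C1=C(O)C=C(O)C(=CC=C(C)C)C1=O | intermediate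
15 | 1-(5,7-dihydroxy-2,2-dimethyl-2H-chromen-8-yl)hexan-1-one | CCCCCC(=O)c1c(O)cc(O)c2c1OC(C)(C)C=C2 | intermediate
16 | N,N-dimethylmethyleneiminium iodide (Eschenmoser's salt) | C=[N+](C)C.[I-] | starting material
17 | 1-{6-[(dimethylamino)methyl]-5,7-dihydroxy-2,2-dimethyl-2H-chromen-8-yl}hexan-1-one | CCCCCC(=O)c1c(O)c(CN(C)C)c(O)c2c1OC(C)(C)C=C2 | intermediate
18 | 8-hexanoyl-7-hydroxy-2,2-dimethyl-6-methylidene-2H-chromen-5(6H)-one, the chromene ortho-quinone methide (not isolated) | CCCCCC(=O)C1=C(O)C(=C)C(=O)C2=C1OC(C)(C)C=C2 | intermediate
19 | (4R)-2-acetyl-6-[(8-hexanoyl-5,7-dihydroxy-2,2-dimethyl-2H-chromen-6-yl)methyl]-4-[(2E)-3,7-dimethylocta-2,6-dien-1-yl]-3,5-dihydroxy-4-methylcyclohexa-2,5-dien-1-one | CCCCCC(=O)c1c(O)c(CC2=C(O)[C@@](C)(C/C=C(\C)CCC=C(C)C)C(O)=C(C(C)=O)C2=O)c(O)c2c1OC(C)(C)C=C2 | target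

**Step count and risks**

Total step count: 8. Longest linear sequence: 5 steps (steps 1, 2, 3, 4, 8); the chromene branch (steps 5, 6, 7) joins at step 8.

Steps most likely to fail:

1. Step 4. The very reactive acid chloride may acylate an enolate oxygen or be attacked twice, or the open-chain tetracarbonyl may stay locked as its lithium chelate and fail to close. The fallback separates the two bond formations and uses a neutral nucleophile. It sets out from 5 and 6: 6 is converted with Me3SiOTf and Et3N in ether into 2,4-bis(trimethylsilyloxy)penta-1,3-diene F1, which should be acylated at its terminal carbon by 5 in CH2Cl2 (−78 °C → rt, Mukaiyama-type acylation). Mild aqueous work-up should give triketo ester 8 as an isolated compound. Ring closure is then carried out on its own with NaOMe in MeOH (or DBU in toluene), under thermodynamic control, and the route is rejoined at 9.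

2. Step 2. The esterase may distinguish the two ester groups poorly or in the opposite sense, or may turn over the lipophilic substrate slowly. The fallback is a classical resolution that sets out from 3. One equivalent of KOH in MeOH at rt should give the racemic half-ester F2. Its salt with 1-phenylethylamine, the (R)-acid salt F3, is purified by fractional crystallisation (the amine is taken as whichever enantiomer gives the less soluble salt with the (R)-acid). Acidification returns to the route at 4. The acid left in the mother liquor is re-methylated (MeI, K2CO3) to 3 and recycled.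

3. Step 6. The electrocyclisation may proceed through the para instead of the ortho phenolic oxygen, so that regioselectivity is poor and material is lost to the 6-acyl isomer. The fallback blocks the para oxygen and sets out from 12. MOMCl (1.05 equiv) and i-Pr2NEt in CH2Cl2 at 0 °C should etherify the most acidic, non-chelated hydroxyl and give 1-[2,6-dihydroxy-4-(methoxymethoxy)phenyl]hexan-1-one F4. Condensation with 13 under the same amine catalysis can then close only through an ortho oxygen and should give 1-[7-hydroxy-5-(methoxymethoxy)-2,2-dimethyl-2H-chromen-8-yl]hexan-1-one F5. HCl in MeOH at 40 °C removes the acetal and returns to the route at 15.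

**Further compounds**

F1 | step 4 | 2,4-bis(trimethylsilyloxy)penta-1,3-diene | C=C(O[Si](C)(C)C)C=C(C)O[Si](C)(C)C
F2 | step 2 | racemic (4E)-2-(methoxycarbonyl)-2,5,9-trimethyldeca-4,8-dienoic acid | OC(=O)C(C)(C/C=C(\C)CCC=C(C)C)C(=O)OC
F3 | step 2 | 1-phenylethylammonium (2R,4E)-2-(methoxycarbonyl)-2,5,9-trimethyldeca-4,8-dienoate (the structure does not show the hand of the amine) | [O-]C(=O)[C@@](C)(C/C=C(\C)CCC=C(C)C)C(=O)OC.CC([NH3+])c1ccccc1
F4 | step 6 | 1-[2,6-dihydroxy-4-(methoxymethoxy)phenyl]hexan-1-one | CCCCCC(=O)c1c(O)cc(OCOC)cc1O
F5 | step 6 | 1-[7-hydroxy-5-(methoxymethoxy)-2,2-dimethyl-2H-chromen-8-yl]hexan-1-one | CCCCCC(=O)c1c(O)cc(OCOC)c2c1OC(C)(C)C=C2
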